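**Retrosynthetic overview**

- Target 14 ⇐ ketone 13 (C6 carbinol by hydroxyl-directed reduction) ⇐ hydroxy ketone 10 (C2 benzoate by acylation, C5 benzoate by inversion of the C5 carbinol).
- Key disconnection: 10 ⇐ cyclopentene α-ketol 9 by an acyloin (α-ketol) shift that inserts C1 between C6 and C2. The enabling feature is the tertiary carbinol C1 (OH, CH2OBz) lying next to ring carbon C6 (carbinol ≡ ketone) and between the oxygenated carbons C2 and C5, which sit symmetrically about the C3=C4 double bond.
- 9 ⇐ meso all-cis triol ketone 8 (enzymatic desymmetrisation) ⇐ 6-methoxyfulvene 4 (singlet oxygen [4+2], then oxidation of the exocyclic enol ether) ⇐ sodium cyclopentadienide 1 + acid chloride 2.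
- Rings: the five-membered carbocycle is bought as cyclopentadienide; the six-membered ring is formed only in step 5, by one-carbon enlargement of that five-membered ring.

Key step: step 5

Assumption: the lipase acetylates the ring carbinol predicted by the empirical large/medium-substituent model for secondary alcohols (quaternary carbon side large, vinyl CH medium), i.e. the 2R carbinol of 8, and the same enzyme cleaves that acetate again in step 7.

**Step 1**
Reactants: 1 sodium cyclopentadienide (2 equiv); 2 2-chloro-2-oxoethyl benzoate (benzoyloxyacetyl chloride)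
Product: 4 2-(cyclopenta-2,4-dien-1-ylidene)-2-methoxyethyl benzoate, via sodium acylcyclopentadienide 3 (not isolated)
Conditions: THF, −78 °C; then MeOTf, −78 to −20 °C
Reagents that add atoms: methyl trifluoromethanesulfonate, COS(=O)(=O)C(F)(F)F
Why: Cyclopentadienide should be C-acylated by the acid chloride much faster than it attacks the benzoate, the second equivalent deprotonates the acidic acylcyclopentadiene to the 6-oxidofulvene 3, and the hard methylating agent alkylates oxygen (6-alkoxyfulvene synthesis by O-alkylation of an acylcyclopentadienide), with no stereocenter formed.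

**Step 2**
Reactants: 4 2-(cyclopenta-2,4-dien-1-ylidene)-2-methoxyethyl benzoate
Product: 6 rac-2-[(2R,5S)-2,5-dihydroxycyclopent-3-en-1-ylidene]-2-methoxyethyl benzoate (cis-diol), via fulvene endoperoxide 5 (not isolated)
Conditions: O2, hν (visible), 5,10,15,20-tetraphenylporphyrin (cat.), CH2Cl2, −78 °C; then thiourea, MeOH, −78 °C to rt; used at once
Reagents that add atoms: dioxygen, O=O
Why: Singlet oxygen should add [4+2] across the ring diene (fulvene photooxygenation) and thiourea reduces the O–O bond of the labile endoperoxide at low temperature, so both ring hydroxyls arise cis on one face.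

**Step 3**
Reactants: 6 rac-2-[(2R,5S)-2,5-dihydroxycyclopent-3-en-1-ylidene]-2-methoxyethyl benzoate
Product: 8 2-oxo-2-[(1s,2R,5S)-1,2,5-trihydroxycyclopent-3-en-1-yl]ethyl benzoate (meso, three hydroxyls cis), via methoxy epoxide 7 (not isolated)
Conditions: mCPBA, NaHCO3, CH2Cl2, 0 °C; then H2O
Reagents that add atoms: 3-chloroperoxybenzoic acid, OOC(=O)c1cccc(Cl)c1; water, O
Why: Rubottom-type oxidation in which the electron-rich exocyclic enol ether is epoxidised in preference to the 1,2-disubstituted ring alkene, hydrogen bonding of the peracid to the two allylic hydroxyls delivers oxygen to their face, and hydrolytic opening of the methoxy epoxide releases methanol and the ketone, so the tertiary hydroxyl should be cis to both ring hydroxyls and the racemate becomes one meso compound.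

**Step 4**
Reactants: 8 2-oxo-2-[(1s,2R,5S)-1,2,5-trihydroxycyclopent-3-en-1-yl]ethyl benzoate
Product: 9 2-[(1S,2R,5S)-2-(acetyloxy)-1,5-dihydroxycyclopent-3-en-1-yl]-2-oxoethyl benzoate
Conditions: Candida antarctica lipase B (immobilised), vinyl acetate, MTBE, 30 °C
Reagents that add atoms: vinyl acetate, CC(=O)OC=C
Why: Enzymatic desymmetrisation of a meso diol by irreversible lipase transesterification, in which the enzyme should acetylate the enantiotopic 2R carbinol that fits the large/medium-substituent model and leave the 5S and the tertiary hydroxyl free.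

**Step 5**
Reactants: 9 2-[(1S,2R,5S)-2-(acetyloxy)-1,5-dihydroxycyclopent-3-en-1-yl]-2-oxoethyl benzoate
Product: 10 [(1S,2S,5R)-5-(acetyloxy)-1,2-dihydroxy-6-oxocyclohex-3-en-1-yl]methyl benzoate
Conditions: Sc(OTf)3 (10 mol %), ClCH2CH2Cl, rt to 50 °C
Reagents that add atoms: none
Why: Lewis-acid-promoted α-ketol (acyloin) rearrangement: Sc(OTf)3 binds the tertiary hydroxyl and the ketone oxygen in a five-membered chelate, and the ring C–C bond lying perpendicular to the carbonyl plane shifts from the carbinol carbon to the carbonyl carbon while the carbinol becomes the ring ketone. The closest known reaction type is the ring enlargement of 1-acylcyclopentanols to 2-hydroxy-2-alkylcyclohexanones, as in the D-homo annulation of 17-hydroxy-20-keto steroids. The six-membered ring is closed not by a cyclisation but by a suprafacial 1,2-shift (one-carbon expansion of the cyclopentene, driven by relief of ring strain and of the eclipsing of three cis oxygens) with retention at the migrating carbon. The new quaternary stereocenter C1 is set by the chelate geometry: with the ketone oxygen syn to the departing hydroxyl, the migrating carbon enters the carbonyl face it flanks, which should place the new tertiary hydroxyl cis to the hydroxyl on the migrating carbon. The step needs migration of the hydroxyl-bearing ring carbon and not the acetoxy-bearing one; this is secured by the free cis hydroxyl, which joins the chelate (tridentate binding turns the carbonyl so that only this C–C bond is aligned) and makes its carbon the more electron-rich migrating group, while the ring face carrying the acyl group bears only hydrogens and gives no opposing steric bias.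

**Step 6**
Reactants: 10 [(1S,2S,5R)-5-(acetyloxy)-1,2-dihydroxy-6-oxocyclohex-3-en-1-yl]methyl benzoate
Product: 11 [(1S,2S,5R)-5-(acetyloxy)-2-(benzoyloxy)-1-hydroxy-6-oxocyclohex-3-en-1-yl]methyl benzoate
Conditions: BzCl, pyridine, DMAP (cat.), CH2Cl2, 0 °C
Reagents that add atoms: benzoyl chloride, O=C(Cl)c1ccccc1
Why: Acylation of the secondary allylic hydroxyl, the tertiary hydroxyl being too hindered to react under these conditions.

**Step 7**
Reactants: 11 [(1S,2S,5R)-5-(acetyloxy)-2-(benzoyloxy)-1-hydroxy-6-oxocyclohex-3-en-1-yl]methyl benzoate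
Product: 12 [(1S,2S,5R)-2-(benzoyloxy)-1,5-dihydroxy-6-oxocyclohex-3-en-1-yl]methyl benzoate
Conditions: Candida antarctica lipase B, phosphate buffer pH 7/acetone, 30 °C
Reagents that add atoms: none
Why: Lipase-catalysed hydrolysis at neutral pH should remove the acetate (the ester of the carbinol configuration the enzyme accepts) without touching the benzoates and without base that could epimerise the α-acyloxy ketone.

**Step 8**
Reactants: 12 [(1S,2S,5R)-2-(benzoyloxy)-1,5-dihydroxy-6-oxocyclohex-3-en-1-yl]methyl benzoate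
Product: 13 [(1S,2S,5S)-2,5-bis(benzoyloxy)-1-hydroxy-6-oxocyclohex-3-en-1-yl]methyl benzoate
Conditions: PPh3, DIAD, BzOH, toluene, 0 °C to rt
Reagents that add atoms: benzoic acid, O=C(O)c1ccccc1
Why: Mitsunobu reaction in which SN2 displacement of the activated α-keto allylic carbinol by benzoate inverts C5 and places the new benzoate trans to the C2 benzoate, the tertiary hydroxyl being inert.

**Step 9**
Reactants: 13 [(1S,2S,5S)-2,5-bis(benzoyloxy)-1-hydroxy-6-oxocyclohex-3-en-1-yl]methyl benzoate
Product: 14 [(1R,2S,5S,6S)-2,5-bis(benzoyloxy)-1,6-dihydroxycyclohex-3-en-1-yl]methyl benzoate (target)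
Conditions: Me4NBH(OAc)3, MeCN/AcOH, −30 °C
Reagents that add atoms: none
Why: Hydroxyl-directed triacetoxyborohydride reduction (Evans–Saksena reduction) in which the borohydride bound to the tertiary hydroxyl delivers hydride from the hydroxyl face, which is also anti to the C5 benzoate, so the C6 hydroxyl should form trans to the C1 hydroxyl and cis to the C5 benzoate.

**Compound list**

1 | sodium cyclopentadienide | [Na+].[CH-]1C=CC=C1 | starting material
2 | 2-chloro-2-oxoethyl benzoate (benzoyloxyacetyl chloride) | O=C(Cl)COC(=O)c1ccccc1 | starting material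
3 | sodium 2-(benzoyloxy)-1-(cyclopenta-2,4-dien-1-ylidene)ethan-1-olate | [Na+].[O-]C(COC(=O)c1ccccc1)=C1C=CC=C1 | intermediate
4 | 2-(cyclopenta-2,4-dien-1-ylidene)-2-methoxyethyl benzoate | COC(COC(=O)c1ccccc1)=C1C=CC=C1 | intermediate
5 | rac-2-(2,3-dioxabicyclo[2.2.1]hept-5-en-7-ylidene)-2-methoxyethyl benzoate (one enantiomer drawn) | CO/C(COC(=O)c1ccccc1)=C1/[C@@H]2C=C[C@H]1OO2 | intermediate
6 | rac-2-[(2R,5S)-2,5-dihydroxycyclopent-3-en-1-ylidene]-2-methoxyethyl benzoate (one enantiomer drawn) | CO/C(COC(=O)c1ccccc1)=C1/[C@@H](O)C=C[C@H]1O | intermediate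
7 | rac-(4,7-dihydroxy-2-methoxy-1-oxaspiro[2.4]hept-5-en-2-yl)methyl benzoate, epoxide oxygen cis to both hydroxyls (one enantiomer drawn) | CO[C@@]1(COC(=O)c2ccccc2)O[C@]12[C@@H](O)C=C[C@H]2O | intermediate
8 | 2-oxo-2-[(1s,2R,5S)-1,2,5-trihydroxycyclopent-3-en-1-yl]ethyl benzoate (meso) | O=C(COC(=O)c1ccccc1)[C@]1(O)[C@@H](O)C=C[C@H]1O | intermediate
9 | 2-[(1S,2R,5S)-2-(acetyloxy)-1,5-dihydroxycyclopent-3-en-1-yl]-2-oxoethyl benzoate | O=C(COC(=O)c1ccccc1)[C@]1(O)[C@@H](O)C=C[C@H]1OC(C)=O | intermediate
10 | [(1S,2S,5R)-5-(acetyloxy)-1,2-dihydroxy-6-oxocyclohex-3-en-1-yl]methyl benzoate | O=C(OC[C@]1(O)[C@@H](O)C=C[C@@H](OC(C)=O)C1=O)c1ccccc1 | intermediate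
11 | [(1S,2S,5R)-5-(acetyloxy)-2-(benzoyloxy)-1-hydroxy-6-oxocyclohex-3-en-1-yl]methyl benzoate | O=C(OC[C@]1(O)[C@@H](OC(=O)c2ccccc2)C=C[C@@H](OC(C)=O)C1=O)c1ccccc1 | intermediate
12 | [(1S,2S,5R)-2-(benzoyloxy)-1,5-dihydroxy-6-oxocyclohex-3-en-1-yl]methyl benzoate | O=C(OC[C@]1(O)[C@@H](OC(=O)c2ccccc2)C=C[C@@H](O)C1=O)c1ccccc1 | intermediate
13 | [(1S,2S,5S)-2,5-bis(benzoyloxy)-1-hydroxy-6-oxocyclohex-3-en-1-yl]methyl benzoate | O=C(OC[C@]1(O)[C@@H](OC(=O)c2ccccc2)C=C[C@H](OC(=O)c2ccccc2)C1=O)c1ccccc1 | intermediate
14 | [(1R,2S,5S,6S)-2,5-bis(benzoyloxy)-1,6-dihydroxycyclohex-3-en-1-yl]methyl benzoate | O=C(OC[C@]1(O)[C@@H](OC(=O)c2ccccc2)C=C[C@H](OC(=O)c2ccccc2)[C@@H]1O)c1ccccc1 | target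

**Step count and risks**

Total step count: 9. Longest linear sequence: 9 steps.

Steps most likely to fail:

1. Step 2. The electron-rich 6-methoxyfulvene may be attacked by singlet oxygen at the enol ether, its endoperoxide may fragment before reduction, or the enol-ether diol may hydrolyse. The fallback avoids the enol ether, sets out from 1 and comes back at 8. Compound 1 is condensed with 1-hydroxypropan-2-one in methanol (fulvene condensation) to 2-(cyclopenta-2,4-dien-1-ylidene)propan-1-ol F1, which is benzoylated to 2-(cyclopenta-2,4-dien-1-ylidene)propyl benzoate F2. Photooxygenation gives the endoperoxide F3, and thiourea reduces it to the racemic cis-diol F4. A hydroxyl-directed Schenck ene reaction (O2, hν, sensitiser, CH2Cl2) on the tetrasubstituted exocyclic alkene should give the tertiary allylic hydroperoxide F5, with oxygen delivered cis to both hydroxyls and hydrogen taken from the methyl group. PPh3 reduces it to the meso triol F6, and Ac2O/pyridine acetylates the two secondary hydroxyls to the diacetate F7. Lemieux–Johnson cleavage (OsO4 cat., NaIO4) of the 1,1-disubstituted alkene gives the ketone diacetate F8, and acid-catalysed methanolysis (HCl, MeOH, 0 °C) returns to 8.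

2. Step 5. The acetoxy-bearing carbon may migrate competitively, the acetyl group may shuttle between the cis oxygens with loss of enantiopurity, or the β-hydroxy ketone may open by retro-aldol cleavage. The fallback sets out from 8 and comes back at 10. The rearrangement is run on the unprotected meso triol 8 with Sc(OTf)3; no ester is present and the two candidate carbons are enantiotopic, so it gives racemic [(1S,2S,5R)-1,2,5-trihydroxy-6-oxocyclohex-3-en-1-yl]methyl benzoate F9. Lipase/vinyl acetate then acetylates the unhindered C5 carbinol of the 5R enantiomer only (kinetic resolution, at most half of the material), which is 10.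

3. Step 8. Benzoate may attack in the SN2′ sense toward the conjugated enone, or elimination and epimerisation α to the ketone may occur. The fallback sets out from 12 and comes back at 13. Tf2O/pyridine at −40 °C gives the C5 triflate F10, and tetrabutylammonium benzoate in toluene displaces it with inversion (sulfonate displacement, favoured at an α-keto carbon) to 13.

**Further compounds**

F1 | step 2 | 2-(cyclopenta-2,4-dien-1-ylidene)propan-1-ol | CC(CO)=C1C=CC=C1
F2 | step 2 | 2-(cyclopenta-2,4-dien-1-ylidene)propyl benzoate | CC(COC(=O)c1ccccc1)=C1C=CC=C1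
F3 | step 2 | rac-2-(2,3-dioxabicyclo[2.2.1]hept-5-en-7-ylidene)propyl benzoate | C/C(COC(=O)c1ccccc1)=C1/[C@@H]2C=C[C@H]1OO2
F4 | step 2 | rac-2-[(2R,5S)-2,5-dihydroxycyclopent-3-en-1-ylidene]propyl benzoate | C/C(COC(=O)c1ccccc1)=C1/[C@@H](O)C=C[C@H]1O
F5 | step 2 | 2-[(1s,2R,5S)-1-hydroperoxy-2,5-dihydroxycyclopent-3-en-1-yl]prop-2-en-1-yl benzoate | C=C(COC(=O)c1ccccc1)[C@]1(OO)[C@@H](O)C=C[C@H]1O
F6 | step 2 | 2-[(1s,2R,5S)-1,2,5-trihydroxycyclopent-3-en-1-yl]prop-2-en-1-yl benzoate | C=C(COC(=O)c1ccccc1)[C@]1(O)[C@@H](O)C=C[C@H]1O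
F7 | step 2 | 2-[(1s,2R,5S)-2,5-bis(acetyloxy)-1-hydroxycyclopent-3-en-1-yl]prop-2-en-1-yl benzoate | C=C(COC(=O)c1ccccc1)[C@]1(O)[C@@H](OC(C)=O)C=C[C@H]1OC(C)=O
F8 | step 2 | 2-[(1s,2R,5S)-2,5-bis(acetyloxy)-1-hydroxycyclopent-3-en-1-yl]-2-oxoethyl benzoate | O=C(COC(=O)c1ccccc1)[C@]1(O)[C@@H](OC(C)=O)C=C[C@H]1OC(C)=O
F9 | step 5 | rac-[(1S,2S,5R)-1,2,5-trihydroxy-6-oxocyclohex-3-en-1-yl]methyl benzoate | O=C(OC[C@]1(O)[C@@H](O)C=C[C@@H](O)C1=O)c1ccccc1
F10 | step 8 | [(1S,2S,5R)-2-(benzoyloxy)-1-hydroxy-6-oxo-5-{[(trifluoromethyl)sulfonyl]oxy}cyclohex-3-en-1-yl]methyl benzoate | O=C(OC[C@]1(O)[C@@H](OC(=O)c2ccccc2)C=C[C@@H](OS(=O)(=O)C(F)(F)F)C1=O)c1ccccc1
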